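**Plan**

1. Numbering: ring C5–C10; C10 carries CH3 and vinyl (C1=C2), C9 OH, C8 the lactone oxygen, C7 the chain C11(=C13H2)–C12(=O), C6 the angelate, C5 the chain C4(=C3H2)–C15HO. The α-methylene γ-lactone ring (C7–C11–C12–O–C8) and the acrolein on C5 are the same C(=CH2)–C=O unit on two ring carbons, and only the C7 copy has a hydroxyl (equatorial O8 on the neighbouring ring carbon) within reach of a five-membered ring.
2. Retrosynthesis: cut C11–C12, C12–O8 and C4–C15 (both acyl carbons become CO) to give the 8,9-diol bis(enol triflate); then the acetonide, the two C–OTf bonds (methyl ketones), the C6 ester, C6–H, C7–C11 and C5–C4 (acetaldehyde aldols), C10–CH3 and C10–vinyl, back to the enone from (−)-quinic acid.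
3. Forward: the cyclohexane is the quinic acid ring throughout; the substituents are joined in the order C10 vinyl, C10 methyl together with the C5 chain, C7 chain, C6 hydride, angelate; the lactone is the only ring made and it closes in the last step.
4. Stereochemistry: C8/C9 are C3/C4 of quinic acid; C10 comes from methyl addition anti to O9; C5 and C7 from aldol additions on the face away from the acetonide (also the all-equatorial arrangement); C6 from equatorial hydride delivery forced by the axial C10 methyl; the key step creates no stereocentre.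

Key step: step 18

Remark: α is the ring face of the C8/C9 oxygens, β the opposite face (that of the C10 methyl); compounds 2–5 are named with quinic acid numbering, later ones with the numbering above.
Assumption: the carbinol centres formed in the two aldol steps are not controlled (anti adducts expected to predominate); they are left undefined in names and SMILES, and both are erased by the oxidation in step 15.

**Route**

Step 1
Reactants: 1 (−)-quinic acid
Product: 2 3,4-O-isopropylidene-1,5-quinide (1,5-lactone, cis-3,4-acetonide, free tertiary 1-OH)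
Conditions: 2,2-dimethoxypropane, TsOH·H2O (cat.), acetone, reflux
Reagents that add atoms: 2,2-dimethoxypropane, COC(C)(C)OC
Why: Acid-catalysed acetal exchange places the acetonide on the only cis-diol (the future C8/C9 oxygens) while the carboxyl lactonises onto the syn 5-OH (acetonide formation with lactonisation), no stereocentre being touched.

Step 2
Reactants: 2 3,4-O-isopropylidene-1,5-quinide
Product: 3 1-(hydroxymethyl)cyclohexane-1,3,4,5-tetrol 3,4-acetonide (free 1-OH, CH2OH and 5-OH)
Conditions: NaBH4, EtOH, 0 °C → rt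
Reagents that add atoms: none
Why: Hydride reduction of the strained, α-oxygenated bridged lactone should give the primary alcohol and release the 5-hydroxyl.

Step 3
Reactants: 3 1-(hydroxymethyl)cyclohexane-1,3,4,5-tetrol 3,4-acetonide
Product: 4 5-hydroxy-3,4-(isopropylidenedioxy)cyclohexanone (5-OH trans to the acetonide)
Conditions: NaIO4, pH 7 phosphate buffer, H2O, 0 °C → rt
Reagents that add atoms: none
Why: Periodate glycol cleavage of the tertiary/primary 1,2-diol removes the former carboxyl carbon and leaves the ring ketone (future C6), the protected cis-diol being inert.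

Step 4
Reactants: 4 5-hydroxy-3,4-(isopropylidenedioxy)cyclohexanone
Product: 6 (4S,5R)-4,5-(isopropylidenedioxy)cyclohex-2-en-1-one (C6 ketone; C5=C10 alkene; 8α,9α-acetonide), via mesylate 5 (not isolated)
Conditions: MsCl, Et3N, CH2Cl2, 0 °C → rt
Reagents that add atoms: none
Why: Mesylation followed by E1cB elimination with triethylamine should give the conjugated enone, the mesylate leaving far faster than the acetonide oxygen on the other side of the ketone.

Step 5
Reactants: 6 (4S,5R)-4,5-(isopropylidenedioxy)cyclohex-2-en-1-one; 7 vinylmagnesium bromide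
Product: 8 6-(trimethylsilyloxy)-10β-vinylcyclohex-5-ene 8α,9α-acetonide
Conditions: CuBr·SMe2 (10 mol %), TMSCl, THF, −78 °C; Et3N quench
Reagents that add atoms: chlorotrimethylsilane, C[Si](C)(C)Cl
Why: Copper-catalysed, TMSCl-accelerated 1,4-addition of the vinyl Grignard should occur anti to the C9 acetonide oxygen with in-situ O-silylation of the enolate; the new C10 centre is erased in step 6.

Step 6
Reactants: 8 6-(trimethylsilyloxy)-10β-vinylcyclohex-5-ene 8α,9α-acetonide
Product: 9 10-vinylcyclohex-5(10)-en-6-one 8α,9α-acetonide (3-vinyl enone)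
Conditions: Pd(OAc)2 (1.05 equiv), MeCN, rt
Reagents that add atoms: none
Why: Saegusa–Ito oxidation, in which the palladium enolate loses H-10 by β-hydride elimination, should restore the C5=C10 enone now bearing the vinyl group.

Step 7
Reactants: 9 10-vinylcyclohex-5(10)-en-6-one 8α,9α-acetonide; 10 acetaldehyde
Product: 12 5β-(1-hydroxyethyl)-10β-methyl-10α-vinylcyclohexan-6-one 8α,9α-acetonide, via bromomagnesium enolate 11 (not isolated)
Conditions: MeMgBr, Cu(OTf)2 (5 mol %), SIMes·HCl (6 mol %), Et2O, −30 → 0 °C; then CH3CHO, −78 °C; aq. NH4Cl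
Reagents that add atoms: methylmagnesium bromide, C[Mg]Br
Why: NHC–copper-catalysed conjugate addition of a Grignard reagent, the catalyst type known to add 1,4 and not 1,6 to cyclic dienones, should deliver methyl to C10 anti to O9 (sets C10), and the regiodefined magnesium enolate then adds to acetaldehyde at C5 on the β face, away from the axial C9 oxygen (aldol trapping, sets C5).

Step 8
Reactants: 12 5β-(1-hydroxyethyl)-10β-methyl-10α-vinylcyclohexan-6-one 8α,9α-acetonide
Product: 13 TBS ether of 12
Conditions: TBSOTf, 2,6-lutidine, CH2Cl2, −78 °C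
Reagents that add atoms: tert-butyldimethylsilyl triflate, CC(C)(C)[Si](C)(C)OS(=O)(=O)C(F)(F)F
Why: Silylation with the silyl triflate and a hindered pyridine base at low temperature protects the aldol hydroxyl without retro-aldol cleavage.

Step 9
Reactants: 13 TBS ether of 12; 10 acetaldehyde
Product: 15 7β-(1-hydroxyethyl)-5β-[1-(TBS-oxy)ethyl]-10β-methyl-10α-vinylcyclohexan-6-one 8α,9α-acetonide, via dicyclohexylboron enolate 14 (not isolated)
Conditions: (c-Hex)2BCl, Et3N, Et2O, −78 → −20 °C; CH3CHO, −78 °C; MeOH, pH 7 buffer, H2O2, 0 °C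
Reagents that add atoms: none
Why: Boron-mediated aldol reaction: the boron chloride/amine pair enolises the only α-methylene (C7), the covalent boron enolate should not expel the β-acetonide oxygen, and the chair-like addition to acetaldehyde takes place anti to the adjacent C8 oxygen on the convex face (sets C7).

Step 10
Reactants: 15 7β-(1-hydroxyethyl)-5β-[1-(TBS-oxy)ethyl]-10β-methyl-10α-vinylcyclohexan-6-one 8α,9α-acetonide
Product: 16 5β,7β-bis[1-(TBS-oxy)ethyl]-10β-methyl-10α-vinylcyclohexan-6-one 8α,9α-acetonide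
Conditions: TBSOTf, 2,6-lutidine, CH2Cl2, −78 → 0 °C
Reagents that add atoms: tert-butyldimethylsilyl triflate, CC(C)(C)[Si](C)(C)OS(=O)(=O)C(F)(F)F
Why: Silyl triflate protection of the second aldol hydroxyl gives a ketone with no free OH, so that only the C6 oxygen is acylated later.

Step 11
Reactants: 16 5β,7β-bis[1-(TBS-oxy)ethyl]-10β-methyl-10α-vinylcyclohexan-6-one 8α,9α-acetonide
Product: 17 6β-alcohol (axial OH, cis to both side chains and to the C10 methyl)
Conditions: L-Selectride, THF, −78 → −20 °C; aq. NH4Cl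
Reagents that add atoms: none
Why: Bulky-hydride reduction should proceed by equatorial attack on the α face, because the axial trajectory is blocked by the syn-axial C10 methyl, and so gives the axial 6β-alcohol (sets C6).

Step 12
Reactants: 18 angelic acid (two equivalents)
Product: 19 angelic anhydride
Conditions: DCC (0.5 equiv), CH2Cl2, 0 °C → rt; filtration
Reagents that add atoms: none
Why: Carbodiimide dehydration of two acid molecules gives the symmetric anhydride under neutral conditions that leave the (Z)-alkene unchanged.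

Step 13
Reactants: 17 6β-alcohol; 19 angelic anhydride
Product: 21 6β-angelate of 17, via lithium alkoxide 20 (not isolated)
Conditions: LiHMDS, THF, −78 °C; then 19, −78 → 0 °C; aq. NH4Cl
Reagents that add atoms: none
Why: Acylation of the preformed lithium alkoxide with the anhydride should esterify the hindered axial hydroxyl without the nucleophilic catalysts that isomerise angelate to tiglate, and TBS ethers should not migrate at this temperature.

Step 14
Reactants: 21 6β-angelate of 17
Product: 22 6β-angeloyloxy-5β,7β-bis(1-hydroxyethyl)-10β-methyl-10α-vinylcyclohexane 8α,9α-acetonide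
Conditions: HF·pyridine, pyridine, THF, 0 °C → rt
Reagents that add atoms: none
Why: Fluoride-mediated desilylation in a buffered, weakly acidic medium should cleave both secondary TBS ethers while sparing the acetonide and the ester and disfavouring acyl migration.

Step 15
Reactants: 22 6β-angeloyloxy-5β,7β-bis(1-hydroxyethyl)-10β-methyl-10α-vinylcyclohexane 8α,9α-acetonide
Product: 23 5β,7β-diacetyl-6β-angeloyloxy-10β-methyl-10α-vinylcyclohexane 8α,9α-acetonide
Conditions: Dess–Martin periodinane, NaHCO3, CH2Cl2, 0 °C → rt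
Reagents that add atoms: none
Why: Dess–Martin oxidation under bicarbonate buffer converts both carbinols into methyl ketones, removing the uncontrolled centres, under conditions too mild for β-elimination of the angelate.

Step 16
Reactants: 23 5β,7β-diacetyl-6β-angeloyloxy-10β-methyl-10α-vinylcyclohexane 8α,9α-acetonide
Product: 25 5β,7β-bis[1-(triflyloxy)vinyl]-6β-angeloyloxy-10β-methyl-10α-vinylcyclohexane 8α,9α-acetonide, via bis(potassium enolate) 24 (not isolated)
Conditions: KHMDS (2.3 equiv), THF, −78 °C; then N-(5-chloro-2-pyridyl)triflimide (2.5 equiv), −78 °C; aq. NH4Cl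
Reagents that add atoms: N-(5-chloropyridin-2-yl)bis(trifluoromethanesulfonyl)imide, O=S(=O)(N(c1ccc(Cl)cn1)S(=O)(=O)C(F)(F)F)C(F)(F)F
Why: Kinetic deprotonation with the bulky amide base should occur at the two methyl groups, not at the tertiary C5/C7 positions from which the C6 ester could be expelled, and O-sulfonylation fixes both terminal enolates (kinetic enol triflate formation).

Step 17
Reactants: 25 bis(enol triflate) acetonide
Product: 26 5β,7β-bis[1-(triflyloxy)vinyl]-6β-angeloyloxy-10β-methyl-10α-vinylcyclohexane-8α,9α-diol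
Conditions: TFA/H2O (9:1), CH2Cl2, 0 °C
Reagents that add atoms: none
Why: Acid-catalysed acetal hydrolysis should free the cis-diol, since enol triflates, the angelate and the alkenes are inert to cold aqueous acid.

Step 18
Reactants: 26 bis(enol triflate) 8α,9α-diol; 27 carbon monoxide
Product: 29 target (CNP0277836.2), via lactone enol triflate 28 (not isolated)
Conditions: Pd(PPh3)4 (10 mol %), CO (1 atm), Et3N (1.2 equiv), THF, 50 °C; Bu3SnH (1.05 equiv) in THF by syringe pump over 4 h; aq. KF work-up
Reagents that add atoms: none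
Why: Proposed new method: Pd(0) adds oxidatively to both C–OTf bonds and CO inserts to give two 2-propenoyl-palladium(II) species; the C12 acyl is attacked by the equatorial C8 hydroxyl on the adjacent ring carbon (5-exo-trig acyl substitution, Et3N taking up TfOH), which closes the trans-fused γ-lactone through C11–C12 and C12–O8, while the C15 acyl has no hydroxyl in reach (O6 is esterified; the axial C9–OH is trans to the C5 chain across C10) and persists until Sn–H transmetalation and reductive elimination give the aldehyde (C4–C15). The closest known reaction types are the Pd-catalysed carbonylative lactonisation of hydroxy enol triflates and the Pd/CO/tin hydride formylation of enol triflates; running both on one substrate in one flask is the untested part. No stereocentre is formed, the trans ring fusion being fixed by C7 and C8 of 26. The selectivity needed is O-capture at C12 before hydride delivery, hydride delivery at C15 before any intermolecular esterification, and no conjugate reduction of the two new Michael acceptors. It is secured by the intramolecular, five-membered reach of the C8 hydroxyl, by the slow addition of a single equivalent of tin hydride so that its standing concentration stays low, and by the CO atmosphere, which keeps vinyl-palladium hydride pathways short-lived.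

**Compound list**

1 | (−)-quinic acid | O[C@@]1(C(=O)O)C[C@@H](O)[C@@H](O)[C@H](O)C1 | starting material
2 | 3,4-O-isopropylidene-1,5-quinide | O[C@@]1(C(=O)O2)C[C@H]3OC(C)(C)O[C@H]3[C@H]2C1 | intermediate
3 | 1-(hydroxymethyl)cyclohexane-1,3,4,5-tetrol 3,4-acetonide | O[C@@]1(CO)C[C@H]2OC(C)(C)O[C@H]2[C@H](O)C1 | intermediate
4 | 5-hydroxy-3,4-(isopropylidenedioxy)cyclohexanone | O=C1C[C@H]2OC(C)(C)O[C@H]2[C@H](O)C1 | intermediate
5 | 5-O-mesylate of 4 (not isolated) | O=C1C[C@H]2OC(C)(C)O[C@H]2[C@H](OS(C)(=O)=O)C1 | intermediate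
6 | (4S,5R)-4,5-(isopropylidenedioxy)cyclohex-2-en-1-one | O=C1C=C[C@@H]2OC(C)(C)O[C@@H]2C1 | intermediate
7 | vinylmagnesium bromide | C=C[Mg]Br | starting material
8 | 6-(trimethylsilyloxy)-10β-vinylcyclohex-5-ene 8α,9α-acetonide | C=C[C@H]1[C@@H]2OC(C)(C)O[C@@H]2CC(O[Si](C)(C)C)=C1 | intermediate
9 | 10-vinylcyclohex-5(10)-en-6-one 8α,9α-acetonide | C=CC1=CC(=O)C[C@H]2OC(C)(C)O[C@@H]12 | intermediate
10 | acetaldehyde | CC=O | starting material
11 | bromomagnesium C5=C6 enolate of the 10β-methyl-10α-vinyl ketone (not isolated) | C=C[C@]1(C)[C@@H]2OC(C)(C)O[C@@H]2CC(O[Mg]Br)=C1 | intermediate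
12 | 5β-(1-hydroxyethyl)-10β-methyl-10α-vinylcyclohexan-6-one 8α,9α-acetonide | C=C[C@]1(C)[C@@H]2OC(C)(C)O[C@@H]2CC(=O)[C@H]1C(C)O | intermediate
13 | TBS ether of 12 | C=C[C@]1(C)[C@@H]2OC(C)(C)O[C@@H]2CC(=O)[C@H]1C(C)O[Si](C)(C)C(C)(C)C | intermediate
14 | dicyclohexylboron C6=C7 enolate of 13 (not isolated) | C=C[C@]1(C)[C@@H]2OC(C)(C)O[C@@H]2C=C(OB(C3CCCCC3)C3CCCCC3)[C@H]1C(C)O[Si](C)(C)C(C)(C)C | intermediate
15 | 7β-(1-hydroxyethyl)-5β-[1-(TBS-oxy)ethyl] ketone acetonide | C=C[C@]1(C)[C@@H]2OC(C)(C)O[C@@H]2[C@@H](C(C)O)C(=O)[C@H]1C(C)O[Si](C)(C)C(C)(C)C | intermediate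
16 | 5β,7β-bis[1-(TBS-oxy)ethyl] ketone acetonide | C=C[C@]1(C)[C@@H]2OC(C)(C)O[C@@H]2[C@@H](C(C)O[Si](C)(C)C(C)(C)C)C(=O)[C@H]1C(C)O[Si](C)(C)C(C)(C)C | intermediate
17 | 6β-alcohol of 16 | C=C[C@]1(C)[C@@H]2OC(C)(C)O[C@@H]2[C@@H](C(C)O[Si](C)(C)C(C)(C)C)[C@@H](O)[C@H]1C(C)O[Si](C)(C)C(C)(C)C | intermediate
18 | angelic acid, (Z)-2-methylbut-2-enoic acid | C/C=C(C)\C(=O)O | starting material
19 | angelic anhydride | C/C=C(C)\C(=O)OC(=O)/C(C)=C\C | intermediate
20 | lithium 6β-alkoxide of 17 (not isolated) | C=C[C@]1(C)[C@@H]2OC(C)(C)O[C@@H]2[C@@H](C(C)O[Si](C)(C)C(C)(C)C)[C@@H](O[Li])[C@H]1C(C)O[Si](C)(C)C(C)(C)C | intermediate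
21 | 6β-angelate of 17 | C=C[C@]1(C)[C@@H]2OC(C)(C)O[C@@H]2[C@@H](C(C)O[Si](C)(C)C(C)(C)C)[C@@H](OC(=O)/C(C)=C\C)[C@H]1C(C)O[Si](C)(C)C(C)(C)C | intermediate
22 | 6β-angeloyloxy-5β,7β-bis(1-hydroxyethyl) acetonide | C=C[C@]1(C)[C@@H]2OC(C)(C)O[C@@H]2[C@@H](C(C)O)[C@@H](OC(=O)/C(C)=C\C)[C@H]1C(C)O | intermediate
23 | 5β,7β-diacetyl-6β-angeloyloxy acetonide | C=C[C@]1(C)[C@@H]2OC(C)(C)O[C@@H]2[C@@H](C(C)=O)[C@@H](OC(=O)/C(C)=C\C)[C@H]1C(C)=O | intermediate
24 | bis(potassium enolate) of 23 (not isolated) | C=C[C@]1(C)[C@@H]2OC(C)(C)O[C@@H]2[C@@H](C(=C)O[K])[C@@H](OC(=O)/C(C)=C\C)[C@H]1C(=C)O[K] | intermediate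
25 | 5β,7β-bis[1-(triflyloxy)vinyl]-6β-angeloyloxy 8α,9α-acetonide | C=C[C@]1(C)[C@@H]2OC(C)(C)O[C@@H]2[C@@H](C(=C)OS(=O)(=O)C(F)(F)F)[C@@H](OC(=O)/C(C)=C\C)[C@H]1C(=C)OS(=O)(=O)C(F)(F)F | intermediate
26 | 5β,7β-bis[1-(triflyloxy)vinyl]-6β-angeloyloxy-8α,9α-diol | C=C[C@]1(C)[C@H](O)[C@H](O)[C@@H](C(=C)OS(=O)(=O)C(F)(F)F)[C@@H](OC(=O)/C(C)=C\C)[C@H]1C(=C)OS(=O)(=O)C(F)(F)F | intermediate
27 | carbon monoxide | [C-]#[O+] | starting material
28 | trans-fused 8α,12-lactone with the C4 enol triflate still in place (not isolated) | C=C[C@]1(C)[C@H](O)[C@@H]2OC(=O)C(=C)[C@H]2[C@@H](OC(=O)/C(C)=C\C)[C@H]1C(=C)OS(=O)(=O)C(F)(F)F | intermediate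
29 | CNP0277836.2 | C=C[C@]1(C)[C@H](O)[C@@H]2OC(=O)C(=C)[C@H]2[C@@H](OC(=O)/C(C)=C\C)[C@H]1C(=C)C=O | target

**Count and risks**

Total: 18 steps. Longest linear sequence: 17 steps (steps 1–11 and 13–18); step 12 is a one-step side branch.

Step 18 (Proposed new method). What may go wrong: hydride transfer to the C12 acylpalladium before the hydroxyl closes the ring, intermolecular esterification at C15, or conjugate reduction of the new enal and methylene lactone by tin hydride. Fallback by known reactions, separating the two events by oxidation level: starting from acetonide 25, which has no free hydroxyl, both enol triflates would be formylated under the established Pd(PPh3)4/CO/Bu3SnH conditions to give the bis-enal acetonide F1. Aqueous TFA then frees the diol, whose C12 aldehyde is taken up by the C8 hydroxyl as the α-methylene lactol F2 while C15 remains an enal. MnO2 in CH2Cl2, which oxidises allylic lactols but not the unactivated C9 alcohol, would convert it into 29.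

Step 7. What may go wrong: 1,6-addition of methyl at the vinyl terminus instead of 1,4-addition, sluggish turnover with the methyl Grignard, or poor facial control in the aldol trapping. Fallback, in which the vinyl group is carried as a benzyloxymethyl group so that no extended conjugation exists when methyl is added: from enone 6, the cuprate made from (benzyloxymethyl)tributylstannane (n-BuLi, then CuBr·SMe2) is added with TMSCl to give the silyl enol ether F3, and Saegusa–Ito oxidation gives the 10-(benzyloxymethyl) enone F4. Ordinary copper-catalysed addition of MeMgBr anti to O9 gives the bromomagnesium enolate F5 (not isolated), which is trapped with acetaldehyde 10 as the aldol F6 and silylated (TBSOTf, 2,6-lutidine) to the TBS ether F7. Hydrogenolysis (H2, Pd/C), possible at this stage because no alkene is present, gives the primary alcohol F8; Dess–Martin oxidation gives the non-enolisable aldehyde F9; Wittig methylenation (Ph3P=CH2, THF, −78 °C) of the aldehyde in the presence of the ketone returns to the route at 13.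

Step 16. What may go wrong: proton transfer from the methyl enolates to C5/C7 followed by E1cB loss of the angelate, attack of an enolate on the neighbouring ester carbonyl (acyl transfer), or γ-deprotonation of the angelate. Fallback, in which the ester is introduced after the triflates: from alcohol 17, the C6 hydroxyl is protected as the p-methoxybenzyl ether F10 (PMB trichloroacetimidate, cat. La(OTf)3). HF·pyridine gives the diol F11 and Dess–Martin oxidation the diketone F12. KHMDS then forms the bis(potassium enolate) F13 (not isolated) next to an ether oxygen that is a poor leaving group and cannot transfer an acyl group, and the pyridyl triflimide gives the bis(enol triflate) F14. DDQ removes the PMB group to give the C6 alcohol F15, whose lithium alkoxide F16 (not isolated; LiHMDS, −78 °C) is acylated with anhydride 19 to rejoin the route at 25.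

Further compounds
F1 | step 18 | 5β,7β-bis(1-formylvinyl)-6β-angeloyloxy-10β-methyl-10α-vinylcyclohexane 8α,9α-acetonide | C=C[C@]1(C)[C@@H]2OC(C)(C)O[C@@H]2[C@@H](C(=C)C=O)[C@@H](OC(=O)/C(C)=C\C)[C@H]1C(=C)C=O
F2 | step 18 | C12 lactol of the target (anomers) | C=C[C@]1(C)[C@H](O)[C@@H]2OC(O)C(=C)[C@H]2[C@@H](OC(=O)/C(C)=C\C)[C@H]1C(=C)C=O
F3 | step 7 | 10β-(benzyloxymethyl)-6-(trimethylsilyloxy)cyclohex-5-ene 8α,9α-acetonide | c1ccccc1COC[C@H]2[C@@H]3OC(C)(C)O[C@@H]3CC(O[Si](C)(C)C)=C2
F4 | step 7 | 10-(benzyloxymethyl)cyclohex-5(10)-en-6-one 8α,9α-acetonide | c1ccccc1COCC2=CC(=O)C[C@H]3OC(C)(C)O[C@@H]23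
F5 | step 7 | bromomagnesium C5=C6 enolate of the 10α-(benzyloxymethyl)-10β-methyl ketone (not isolated) | c1ccccc1COC[C@]2(C)[C@@H]3OC(C)(C)O[C@@H]3CC(O[Mg]Br)=C2
F6 | step 7 | 10α-(benzyloxymethyl)-5β-(1-hydroxyethyl)-10β-methylcyclohexan-6-one 8α,9α-acetonide | c1ccccc1COC[C@]2(C)[C@@H]3OC(C)(C)O[C@@H]3CC(=O)[C@H]2C(C)O
F7 | step 7 | TBS ether of F6 | c1ccccc1COC[C@]2(C)[C@@H]3OC(C)(C)O[C@@H]3CC(=O)[C@H]2C(C)O[Si](C)(C)C(C)(C)C
F8 | step 7 | 10α-(hydroxymethyl)-10β-methyl-5β-[1-(TBS-oxy)ethyl]cyclohexan-6-one 8α,9α-acetonide | OC[C@]1(C)[C@@H]2OC(C)(C)O[C@@H]2CC(=O)[C@H]1C(C)O[Si](C)(C)C(C)(C)C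
F9 | step 7 | 10α-formyl-10β-methyl-5β-[1-(TBS-oxy)ethyl]cyclohexan-6-one 8α,9α-acetonide | O=C[C@]1(C)[C@@H]2OC(C)(C)O[C@@H]2CC(=O)[C@H]1C(C)O[Si](C)(C)C(C)(C)C
F10 | step 16 | 6β-(p-methoxybenzyl) ether of 17 | C=C[C@]1(C)[C@@H]2OC(C)(C)O[C@@H]2[C@@H](C(C)O[Si](C)(C)C(C)(C)C)[C@@H](OCc3ccc(OC)cc3)[C@H]1C(C)O[Si](C)(C)C(C)(C)C
F11 | step 16 | 6β-(PMB-oxy)-5β,7β-bis(1-hydroxyethyl) acetonide | C=C[C@]1(C)[C@@H]2OC(C)(C)O[C@@H]2[C@@H](C(C)O)[C@@H](OCc3ccc(OC)cc3)[C@H]1C(C)O
F12 | step 16 | 5β,7β-diacetyl-6β-(PMB-oxy) acetonide | C=C[C@]1(C)[C@@H]2OC(C)(C)O[C@@H]2[C@@H](C(C)=O)[C@@H](OCc3ccc(OC)cc3)[C@H]1C(C)=O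
F13 | step 16 | bis(potassium enolate) of F12 (not isolated) | C=C[C@]1(C)[C@@H]2OC(C)(C)O[C@@H]2[C@@H](C(=C)O[K])[C@@H](OCc3ccc(OC)cc3)[C@H]1C(=C)O[K]
F14 | step 16 | 5β,7β-bis[1-(triflyloxy)vinyl]-6β-(PMB-oxy) acetonide | C=C[C@]1(C)[C@@H]2OC(C)(C)O[C@@H]2[C@@H](C(=C)OS(=O)(=O)C(F)(F)F)[C@@H](OCc3ccc(OC)cc3)[C@H]1C(=C)OS(=O)(=O)C(F)(F)F
F15 | step 16 | 5β,7β-bis[1-(triflyloxy)vinyl]-6β-hydroxy acetonide | C=C[C@]1(C)[C@@H]2OC(C)(C)O[C@@H]2[C@@H](C(=C)OS(=O)(=O)C(F)(F)F)[C@@H](O)[C@H]1C(=C)OS(=O)(=O)C(F)(F)F
F16 | step 16 | lithium 6β-alkoxide of F15 (not isolated) | C=C[C@]1(C)[C@@H]2OC(C)(C)O[C@@H]2[C@@H](C(=C)OS(=O)(=O)C(F)(F)F)[C@@H](O[Li])[C@H]1C(=C)OS(=O)(=O)C(F)(F)F
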